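The hydroazulene is cut at C4–C5 of the seven-membered ring. Once the C3=C3a ring-fusion alkene is traced back to a C3a ketone, the C6=C7 alkene lies γ,δ to that carbonyl, which is the imprint of a Claisen shift. One thermal [3,3] step on a 2-methylidene-oxolane, whose oxygen-bearing carbon carries a 3-(PMB-oxy)prop-1-en-2-yl group, forms C4–C5, breaks C7–O and expands the five-membered ether to the cycloheptenone. The precursor already holds the C8a quaternary centre, set by two anti-selective alkylations of a chiral-pool lactone, and a ketal-masked isopropyl ketone chain. McMurry closure of the five-membered ring and a Mitsunobu esterification complete the route.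

Key step: step 11

Remark on the chemistry: hydroazulene numbering is used for the target (C3 isopropyl, C3a and C8a ring fusion, C6 bearing the CH2O arm, C8a methyl). The stereodescriptors were checked and (5S) in lactone 1 leads to (8aR) in the target. The arm is carried as a 4-methoxybenzyl ether, not a silyl ether, because an α-silyloxymethyllithium would rearrange by silyl migration, whereas the PMB ether survives ketal hydrolysis and the titanium coupling.

Step 1
Reactants: 1 (5S)-5-(hydroxymethyl)oxolan-2-one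
Product: 2 (5S)-5-[(trityloxy)methyl]oxolan-2-one
Conditions: TrCl, Et3N, DMAP (cat.), CH2Cl2, rt
Reagents that add atoms: trityl chloride, ClC(c1ccccc1)(c1ccccc1)c1ccccc1
Why: Standard O-tritylation of a primary alcohol (etherification through the trityl cation), which leaves the stereocentre untouched and installs the bulky group that will shield one lactone face.

Step 2
Reactants: 2 (5S)-5-[(trityloxy)methyl]oxolan-2-one
Product: 4 (3R,5S)-3-methyl-5-[(trityloxy)methyl]oxolan-2-one, via lithium enolate 3 (not isolated)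
Conditions: LiN(iPr)2, THF, −78 °C; then MeI, −78 °C
Reagents that add atoms: iodomethane, CI
Why: Lactone enolate alkylation in which MeI approaches the planar enolate on the face opposite the CH2OTr group, so the methyl group should end up trans to it (C3 = R).

Step 3
Reactants: 5 4-methylpent-1-en-3-one
Product: 7 2-(2-iodoethyl)-2-(propan-2-yl)-1,3-dioxolane, via silyl enol ether 6 (not isolated)
Conditions: Me3SiCl, NaI, MeCN, 0 °C; then HOCH2CH2OH, rt
Reagents that add atoms: sodium iodide, [Na+].[I-]; ethylene glycol, OCCO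
Why: Conjugate addition of Me3SiI generated in the flask to the vinyl ketone, followed by ketalization of the resulting silyl enol ether with the diol, is a known one-flask halo-ketalization giving β-iodo ketals.

Step 4
Reactants: 4 (3R,5S)-3-methyl-5-[(trityloxy)methyl]oxolan-2-one; 7 2-(2-iodoethyl)-2-(propan-2-yl)-1,3-dioxolane
Product: 9 (3R,5S)-3-methyl-3-{2-[2-(propan-2-yl)-1,3-dioxolan-2-yl]ethyl}-5-[(trityloxy)methyl]oxolan-2-one, via lithium enolate 8 (not isolated)
Conditions: LiN(iPr)2, THF, −78 °C; then 7, DMPU, −78 to −20 °C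
Reagents that add atoms: none
Why: Second lactone enolate alkylation (SN2 at a primary iodide, accelerated by DMPU) in which the electrophile again enters anti to CH2OTr, so the chain should stand trans and the methyl cis to that group, fixing the quaternary carbon (future C8a) as R.

Step 5
Reactants: 9 (3R,5S)-3-methyl-3-{2-[2-(propan-2-yl)-1,3-dioxolan-2-yl]ethyl}-5-[(trityloxy)methyl]oxolan-2-one
Product: 10 (3R,5S)-5-(hydroxymethyl)-3-methyl-3-{2-[2-(propan-2-yl)-1,3-dioxolan-2-yl]ethyl}oxolan-2-one
Conditions: TsOH·H2O (cat.), HOCH2CH2OH/THF, rt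
Reagents that add atoms: none
Why: Acid-catalysed solvolysis of the trityl ether (SN1 transfer of the trityl cation to the diol), in which ethylene glycol as acceptor keeps the dioxolane closed and the γ-lactone is stable to catalytic acid.

Step 6
Reactants: 10 (3R,5S)-5-(hydroxymethyl)-3-methyl-3-{2-[2-(propan-2-yl)-1,3-dioxolan-2-yl]ethyl}oxolan-2-one
Product: 11 (2S,4R)-4-methyl-5-oxo-4-{2-[2-(propan-2-yl)-1,3-dioxolan-2-yl]ethyl}oxolane-2-carbaldehyde
Conditions: TEMPO (cat.), PhI(OAc)2, CH2Cl2, rt
Reagents that add atoms: none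
Why: Oxoammonium (TEMPO) oxidation of a primary alcohol stops at the aldehyde under base-free conditions, so the oxygen-bearing stereocentre should not epimerise and the ketal is spared.

Step 7
Reactants: 12 (tributylstannyl)methanol
Product: 13 tributyl{[(4-methoxybenzyl)oxy]methyl}stannane
Conditions: NaH, 4-MeOC6H4CH2Cl, Bu4NI (cat.), THF/DMF, 0 °C to rt
Reagents that add atoms: 4-methoxybenzyl chloride, COc1ccc(CCl)cc1
Why: Williamson etherification of the stannylmethanol alkoxide, the usual way to make α-alkoxymethylstannanes.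

Step 8
Reactants: 11 (2S,4R)-4-methyl-5-oxo-4-{2-[2-(propan-2-yl)-1,3-dioxolan-2-yl]ethyl}oxolane-2-carbaldehyde; 13 tributyl{[(4-methoxybenzyl)oxy]methyl}stannane
Product: 15 (3R,5S)-5-{1-hydroxy-2-[(4-methoxybenzyl)oxy]ethyl}-3-methyl-3-{2-[2-(propan-2-yl)-1,3-dioxolan-2-yl]ethyl}oxolan-2-one (both carbinol epimers), via alkoxymethyllithium 14 (not isolated)
Conditions: 13, n-BuLi, THF, −78 °C; then 11, −78 °C; AcOH quench at −78 °C
Reagents that add atoms: none
Why: Tin–lithium exchange gives the α-alkoxymethyllithium, whose 1,2-addition to the aldehyde at −78 °C should far outpace attack on the hindered α-quaternary lactone; the new carbinol centre forms unselectively, which does not matter because step 9 oxidises it.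

Step 9
Reactants: 15 (3R,5S)-5-{1-hydroxy-2-[(4-methoxybenzyl)oxy]ethyl}-3-methyl-3-{2-[2-(propan-2-yl)-1,3-dioxolan-2-yl]ethyl}oxolan-2-one
Product: 16 (3R,5S)-5-{[(4-methoxybenzyl)oxy]acetyl}-3-methyl-3-{2-[2-(propan-2-yl)-1,3-dioxolan-2-yl]ethyl}oxolan-2-one
Conditions: Dess–Martin periodinane, NaHCO3, CH2Cl2, 0 °C to rt
Reagents that add atoms: none
Why: Dess–Martin oxidation of the secondary alcohol to the α-alkoxy ketone under buffered, non-basic conditions that spare the ketal, the PMB ether, the lactone and the adjacent stereocentre.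

Step 10
Reactants: 16 (3R,5S)-5-{[(4-methoxybenzyl)oxy]acetyl}-3-methyl-3-{2-[2-(propan-2-yl)-1,3-dioxolan-2-yl]ethyl}oxolan-2-one
Product: 18 (3R,5S)-5-{3-[(4-methoxybenzyl)oxy]prop-1-en-2-yl}-3-methyl-2-methylidene-3-{2-[2-(propan-2-yl)-1,3-dioxolan-2-yl]ethyl}oxolane, via methylenated lactone 17 (not isolated)
Conditions: Cp2TiMe2 (excess), toluene/THF, 70 °C, dark; basic alumina work-up
Reagents that add atoms: dimethyltitanocene Cp2TiMe2, C[Ti+2]C.c1cc[cH-]c1.c1cc[cH-]c1
Why: Petasis methylenation converts first the ketone and then the lactone carbonyl into C=CH2 without base, so the oxygen-bearing centre should keep its configuration, and the exocyclic enol ether cannot migrate into the ring because the neighbouring carbon is quaternary.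

Step 11
Reactants: 18 (3R,5S)-5-{3-[(4-methoxybenzyl)oxy]prop-1-en-2-yl}-3-methyl-2-methylidene-3-{2-[2-(propan-2-yl)-1,3-dioxolan-2-yl]ethyl}oxolane
Product: 19 (2R)-5-{[(4-methoxybenzyl)oxy]methyl}-2-methyl-2-{2-[2-(propan-2-yl)-1,3-dioxolan-2-yl]ethyl}cyclohept-4-en-1-one
Conditions: degassed toluene, Et3N (trace), base-washed sealed tube, 185 °C
Reagents that add atoms: none
Why: A concerted [3,3]-sigmatropic (Claisen) shift of the allyl vinyl ether CH2=C(–O–)–O–CH–C(=CH2) joins the two exocyclic methylene carbons (C4–C5) while the ring C7–O bond breaks and the enol ether becomes the C3a ketone, and carbonyl formation makes the shift irreversible. The closest known reaction type is the thermal Claisen ring expansion of 2-methylene-5-vinyltetrahydrofurans to cyclohept-4-enones. The seven-membered ring closes by a two-carbon ring expansion through a boat-like six-centre transition state bridged by the C8–C8a tether, not by an exo or endo chain cyclisation, and the ring forces the new C6=C7 alkene to be cis. No stereocentre is created: C8a is carried over unchanged and the oxygen-bearing centre is consumed. The step needs the [3,3] path to outrun protonation or isomerisation of the enol ether; the quaternary C8a leaves no hydrogen for double-bond migration into the ring, base-washed glass and a trace of amine exclude acid, and the alkenyl group sits cis to the small methyl group, so the termini meet on the face away from the ketal chain.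

Step 12
Reactants: 19 (2R)-5-{[(4-methoxybenzyl)oxy]methyl}-2-methyl-2-{2-[2-(propan-2-yl)-1,3-dioxolan-2-yl]ethyl}cyclohept-4-en-1-one
Product: 20 (2R)-5-{[(4-methoxybenzyl)oxy]methyl}-2-methyl-2-(4-methyl-3-oxopentyl)cyclohept-4-en-1-one
Conditions: 1 M aq. HCl, THF, rt
Reagents that add atoms: water, O
Why: Acid-catalysed acetal hydrolysis frees the isopropyl ketone, while the PMB ether, the trisubstituted alkene and the quaternary α-carbon (which cannot epimerise) should be unaffected by dilute acid at room temperature.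

Step 13
Reactants: 20 (2R)-5-{[(4-methoxybenzyl)oxy]methyl}-2-methyl-2-(4-methyl-3-oxopentyl)cyclohept-4-en-1-one
Product: 21 (8aR)-6-{[(4-methoxybenzyl)oxy]methyl}-8a-methyl-3-(propan-2-yl)-1,2,4,5,8,8a-hexahydroazulene
Conditions: TiCl3(DME)1.5, Zn–Cu couple, DME, reflux; slow addition of 20
Reagents that add atoms: none
Why: Intramolecular McMurry coupling, in which low-valent titanium joins the two ketone carbons of the 1,5-diketone with loss of both oxygens, should close the cyclopentene and give the tetrasubstituted C3=C3a alkene; ethers and isolated alkenes are tolerated and high dilution suppresses intermolecular coupling.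

Step 14
Reactants: 21 (8aR)-6-{[(4-methoxybenzyl)oxy]methyl}-8a-methyl-3-(propan-2-yl)-1,2,4,5,8,8a-hexahydroazulene
Product: 22 [(8aR)-8a-methyl-3-(propan-2-yl)-1,2,4,5,8,8a-hexahydroazulen-6-yl]methanol
Conditions: DDQ, CH2Cl2/pH 7 buffer, 0 °C
Reagents that add atoms: none
Why: Oxidative PMB cleavage (hydride abstraction from the electron-rich benzylic position by DDQ, then hydrolysis) runs near neutrality at 0 °C, so neither alkene should migrate.

Step 15
Reactants: 22 [(8aR)-8a-methyl-3-(propan-2-yl)-1,2,4,5,8,8a-hexahydroazulen-6-yl]methanol; 23 4-hydroxy-3-methoxybenzoic acid (vanillic acid)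
Product: 24 [(8aR)-8a-methyl-3-(propan-2-yl)-1,2,4,5,8,8a-hexahydroazulen-6-yl]methyl 4-hydroxy-3-methoxybenzoate
Conditions: PPh3, DIAD, THF, 0 °C to rt
Reagents that add atoms: none
Why: Mitsunobu esterification, in which the carboxylic acid (far more acidic than the phenol) acts as the pronucleophile and displaces the activated primary allylic oxygen by SN2, a chemoselectivity known for phenolic acids, so the phenol needs no protection and no stereocentre is touched.

Compound list
1 | (5S)-5-(hydroxymethyl)oxolan-2-one | O=C1CC[C@@H](CO)O1 | starting material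
2 | (5S)-5-[(trityloxy)methyl]oxolan-2-one | O=C1CC[C@@H](COC(c2ccccc2)(c2ccccc2)c2ccccc2)O1 | intermediate
3 | lithium (5S)-5-[(trityloxy)methyl]-4,5-dihydrofuran-2-olate (lithium enolate of 2) | [Li]OC1=CC[C@@H](COC(c2ccccc2)(c2ccccc2)c2ccccc2)O1 | intermediate
4 | (3R,5S)-3-methyl-5-[(trityloxy)methyl]oxolan-2-one | O=C1O[C@H](COC(c2ccccc2)(c2ccccc2)c2ccccc2)C[C@H]1C | intermediate
5 | 4-methylpent-1-en-3-one | C=CC(=O)C(C)C | starting material
6 | [(1-iodo-4-methylpent-2-en-3-yl)oxy]trimethylsilane (silyl enol ether) | CC(C)C(O[Si](C)(C)C)=CCI | intermediate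
7 | 2-(2-iodoethyl)-2-(propan-2-yl)-1,3-dioxolane | CC(C)C1(CCI)OCCO1 | intermediate
8 | lithium (5S)-3-methyl-5-[(trityloxy)methyl]-4,5-dihydrofuran-2-olate (lithium enolate of 4) | [Li]OC1=C(C)C[C@@H](COC(c2ccccc2)(c2ccccc2)c2ccccc2)O1 | intermediate
9 | (3R,5S)-3-methyl-3-{2-[2-(propan-2-yl)-1,3-dioxolan-2-yl]ethyl}-5-[(trityloxy)methyl]oxolan-2-one | O=C1O[C@H](COC(c2ccccc2)(c2ccccc2)c2ccccc2)C[C@@]1(C)CCC3(C(C)C)OCCO3 | intermediate
10 | (3R,5S)-5-(hydroxymethyl)-3-methyl-3-{2-[2-(propan-2-yl)-1,3-dioxolan-2-yl]ethyl}oxolan-2-one | O=C1O[C@H](CO)C[C@@]1(C)CCC2(C(C)C)OCCO2 | intermediate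
11 | (2S,4R)-4-methyl-5-oxo-4-{2-[2-(propan-2-yl)-1,3-dioxolan-2-yl]ethyl}oxolane-2-carbaldehyde | O=C1O[C@H](C=O)C[C@@]1(C)CCC2(C(C)C)OCCO2 | intermediate
12 | (tributylstannyl)methanol | CCCC[Sn](CCCC)(CCCC)CO | starting material
13 | tributyl{[(4-methoxybenzyl)oxy]methyl}stannane | CCCC[Sn](CCCC)(CCCC)COCc1ccc(OC)cc1 | intermediate
14 | {[(4-methoxybenzyl)oxy]methyl}lithium | [Li]COCc1ccc(OC)cc1 | intermediate
15 | (3R,5S)-5-{1-hydroxy-2-[(4-methoxybenzyl)oxy]ethyl}-3-methyl-3-{2-[2-(propan-2-yl)-1,3-dioxolan-2-yl]ethyl}oxolan-2-one (both carbinol epimers) | O=C1O[C@H](C(O)COCc2ccc(OC)cc2)C[C@@]1(C)CCC3(C(C)C)OCCO3 | intermediate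
16 | (3R,5S)-5-{[(4-methoxybenzyl)oxy]acetyl}-3-methyl-3-{2-[2-(propan-2-yl)-1,3-dioxolan-2-yl]ethyl}oxolan-2-one | O=C1O[C@H](C(=O)COCc2ccc(OC)cc2)C[C@@]1(C)CCC3(C(C)C)OCCO3 | intermediate
17 | (3R,5S)-5-{3-[(4-methoxybenzyl)oxy]prop-1-en-2-yl}-3-methyl-3-{2-[2-(propan-2-yl)-1,3-dioxolan-2-yl]ethyl}oxolan-2-one | O=C1O[C@H](C(=C)COCc2ccc(OC)cc2)C[C@@]1(C)CCC3(C(C)C)OCCO3 | intermediate
18 | (3R,5S)-5-{3-[(4-methoxybenzyl)oxy]prop-1-en-2-yl}-3-methyl-2-methylidene-3-{2-[2-(propan-2-yl)-1,3-dioxolan-2-yl]ethyl}oxolane | C=C1O[C@H](C(=C)COCc2ccc(OC)cc2)C[C@@]1(C)CCC3(C(C)C)OCCO3 | intermediate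
19 | (2R)-5-{[(4-methoxybenzyl)oxy]methyl}-2-methyl-2-{2-[2-(propan-2-yl)-1,3-dioxolan-2-yl]ethyl}cyclohept-4-en-1-one | COc1ccc(COCC2=CC[C@@](C)(CCC3(C(C)C)OCCO3)C(=O)CC2)cc1 | intermediate
20 | (2R)-5-{[(4-methoxybenzyl)oxy]methyl}-2-methyl-2-(4-methyl-3-oxopentyl)cyclohept-4-en-1-one | COc1ccc(COCC2=CC[C@@](C)(CCC(=O)C(C)C)C(=O)CC2)cc1 | intermediate
21 | (8aR)-6-{[(4-methoxybenzyl)oxy]methyl}-8a-methyl-3-(propan-2-yl)-1,2,4,5,8,8a-hexahydroazulene | COc1ccc(COCC2=CC[C@@]3(C)CCC(C(C)C)=C3CC2)cc1 | intermediate
22 | [(8aR)-8a-methyl-3-(propan-2-yl)-1,2,4,5,8,8a-hexahydroazulen-6-yl]methanol | OCC1=CC[C@@]2(C)CCC(C(C)C)=C2CC1 | intermediate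
23 | 4-hydroxy-3-methoxybenzoic acid (vanillic acid) | COc1cc(C(=O)O)ccc1O | starting material
24 | [(8aR)-8a-methyl-3-(propan-2-yl)-1,2,4,5,8,8a-hexahydroazulen-6-yl]methyl 4-hydroxy-3-methoxybenzoate | COc1cc(C(=O)OCC2=CC[C@@]3(C)CCC(C(C)C)=C3CC2)ccc1O | target

Total step count: 15.
Longest linear sequence: 13 steps (1, 2, 4, 5, 6, 8, 9, 10, 11, 12, 13, 14, 15); steps 3 and 7 each prepare a fragment in one operation.

Steps most likely to fail

Step 11. The enol ether may be protonated or ionised by traces of acid, or the substrate may decompose at the temperature required before the sigmatropic shift occurs. The fallback replaces the rearrangement by ring-closing metathesis; it sets out from 10 and comes back to the route at 19. Appel iodination of 10 (I2, PPh3, imidazole) would give iodide F1. Zinc dust in ethanol would open the β-acyloxy iodide by reductive elimination to pentenoic acid F2 with the quaternary centre intact, and MeLi would convert this hindered acid into methyl ketone F3. Its lithium enolate (LiN(iPr)2; only the methyl side can enolise) would be alkylated with allylic chloride F4, itself made from 3-chloro-2-(chloromethyl)prop-1-ene and sodium 4-methoxybenzyl oxide, to give dienone F5. Ring-closing metathesis with the second-generation Grubbs catalyst would then form the C6=C7 alkene and deliver 19.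

Step 13. The coupling may stall before deoxygenation at the hindered, fully substituted centres, or low-valent titanium may attack the allylic ether or couple two molecules. The fallback separates C–C bond formation from deoxygenation; it sets out from 20 and comes back at 21. SmI2 in THF would effect the ketone–ketone pinacol cyclisation to cis-diol F6, thiophosgene/DMAP would convert it into cyclic thiocarbonate F7, and heating with P(OMe)3 (Corey–Winter olefination) would give 21.

Step 4. The SN2 reaction of the hindered, fully substituted enolate with the unactivated iodide may be slow, so that elimination of HI from 7 or proton transfer competes. The fallback forms the same bond by conjugate addition; it sets out from 4 and comes back at 10. Enolate 8 would be added to enone 5 at −78 °C (Michael addition, same anti approach) to give keto lactone F8, and TsOH with ethylene glycol under azeotropic removal of water would ketalise the ketone and cleave the trityl ether in one operation to give 10.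

Further compounds
F1 | step 11 | (3R,5S)-5-(iodomethyl)-3-methyl-3-{2-[2-(propan-2-yl)-1,3-dioxolan-2-yl]ethyl}oxolan-2-one | O=C1O[C@H](CI)C[C@@]1(C)CCC2(C(C)C)OCCO2
F2 | step 11 | (2R)-2-methyl-2-{2-[2-(propan-2-yl)-1,3-dioxolan-2-yl]ethyl}pent-4-enoic acid | C=CC[C@@](C(=O)O)(C)CCC1(C(C)C)OCCO1
F3 | step 11 | (3R)-3-methyl-3-{2-[2-(propan-2-yl)-1,3-dioxolan-2-yl]ethyl}hex-5-en-2-one | C=CC[C@@](C(C)=O)(C)CCC1(C(C)C)OCCO1
F4 | step 11 | 1-({[2-(chloromethyl)prop-2-en-1-yl]oxy}methyl)-4-methoxybenzene | C=C(CCl)COCc1ccc(OC)cc1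
F5 | step 11 | (6R)-2-{[(4-methoxybenzyl)oxy]methyl}-6-methyl-6-{2-[2-(propan-2-yl)-1,3-dioxolan-2-yl]ethyl}nona-1,8-dien-5-one | C=CC[C@@](C(=O)CCC(=C)COCc1ccc(OC)cc1)(C)CCC2(C(C)C)OCCO2
F6 | step 13 | (8aR)-6-{[(4-methoxybenzyl)oxy]methyl}-8a-methyl-3-(propan-2-yl)-1,2,3,3a,4,5,8,8a-octahydroazulene-3,3a-diol (cis-diol) | COc1ccc(COCC2=CC[C@@]3(C)CCC(O)(C(C)C)C3(O)CC2)cc1
F7 | step 13 | cyclic 3,3a-thiocarbonate of F6 (1,3-dioxolane-2-thione fused across C3–C3a) | COc1ccc(COCC2=CC[C@@]3(C)CCC4(C(C)C)OC(=S)OC34CC2)cc1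
F8 | step 4 | (3R,5S)-3-methyl-3-(4-methyl-3-oxopentyl)-5-[(trityloxy)methyl]oxolan-2-one | O=C1O[C@H](COC(c2ccccc2)(c2ccccc2)c2ccccc2)C[C@@]1(C)CCC(=O)C(C)C
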